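**Plan**

- Retrosynthesis: the C3 ketone is taken back to a carbinol and the ring is cut at C2–C3 (Reformatsky). The chain is then cut at the ester C1–O(C13), at the diene bond C10–C11 (Suzuki–Miyaura), at the enol ether bond O–C6 (C–O coupling of an alkenyl iodide) and at C5–C6 (acetylide opening of an epoxide).
- Forward: a C3–C5 glycidate and a C6–C10 alkyne are joined at C5–C6, the C6 methyl enol ether is built, the C11–C13 alkenyl boronate is attached at C10, and C13–OH is acylated with the C1–C2 unit. The only ring, the 14-membered lactone, closes last at C2–C3.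
- Enabling feature: C2 lies between the lactone carbonyl C1 and the ketone C3 of the 14-membered ring. C2–C3 is therefore an aldol-type bond that can be made without stereocontrol, with C2 set afterwards by equilibration. C4 is fully substituted, so the C3 aldehyde cannot enolise.
- Stereochemistry: C4 from Sharpless epoxidation, C8 from Evans alkylation, C13 from lipase resolution, 6E from syn-hydrosilylation followed by two stereoretentive substitutions, 11Z from anti-carbomagnesiation, C2 by equilibration (C3 is erased by oxidation).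

Key step: step 20

Remarks on the chemistry:

- Numbering: C1 is the lactone carbonyl and C13 the ring carbon that bears the lactone oxygen. TBS = tert-butyl(dimethyl)silyl, TES = triethylsilyl, pin = pinacolato, TBSO-methyl = CH2OTBS.
- Assumption: C2 of the target is configurationally labile because it lies between two carbonyl groups. The (2R) configuration asked for is therefore taken to be the one preferred at equilibrium in the 14-membered ring.
- Once the methyl enol ether is in place, all work-ups and chromatography are kept neutral to basic (Et3N-doped silica).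

**Route**

Step 1
Reactants: 1 2-methylidenepropane-1,3-diol
Product: 2 2-(TBSO-methyl)prop-2-en-1-ol
Conditions: TBSCl (1 equiv), imidazole, 1 (3 equiv), THF, 0 °C → rt
Reagents that add atoms: tert-butyl(chloro)dimethylsilane, CC(C)(C)[Si](C)(C)Cl
Why: Statistical monosilylation of the symmetric allylic diol, used in excess, protects one primary hydroxyl as its TBS ether and leaves the other free to direct the epoxidation, and no stereocentre is formed.

Step 2
Reactants: 2 2-(TBSO-methyl)prop-2-en-1-ol
Product: 3 (R)-[2-(TBSO-methyl)oxiran-2-yl]methanol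
Conditions: Ti(OiPr)4 (10 mol%), D-(−)-diethyl tartrate (12 mol%), t-BuOOH, 4 Å MS, CH2Cl2, −20 °C
Reagents that add atoms: tert-butyl hydroperoxide, CC(C)(C)OO
Why: Sharpless asymmetric epoxidation of the 2-substituted allylic alcohol with D-(−)-diethyl tartrate delivers oxygen to the alkene face that gives the (R)-epoxide, which fixes the future C4 centre.

Step 3
Reactants: 3 (R)-[2-(TBSO-methyl)oxiran-2-yl]methanol
Product: 4 (R)-2-(TBSO-methyl)oxirane-2-carboxylic acid
Conditions: TEMPO (cat.), PhI(OAc)2, MeCN/H2O, rt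
Reagents that add atoms: water, O
Why: TEMPO-catalysed oxidation with PhI(OAc)2 in aqueous acetonitrile takes the primary alcohol through the aldehyde hydrate to the glycidic acid without touching the epoxide or the silyl ether, and the quaternary centre cannot epimerise.

Step 4
Reactants: 4 (R)-2-(TBSO-methyl)oxirane-2-carboxylic acid
Product: 5 methyl (R)-2-(TBSO-methyl)oxirane-2-carboxylate
Conditions: MeI, K2CO3, DMF, 0 °C → rt
Reagents that add atoms: iodomethane, CI
Why: O-alkylation of the potassium carboxylate with iodomethane (SN2 esterification) gives the methyl ester under conditions too mild to open the epoxide.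

Step 5
Reactants: 6 (R)-4-benzyl-3-propanoyl-1,3-oxazolidin-2-one; 7 2,3-dibromoprop-1-ene
Product: 9 (4R)-4-benzyl-3-[(2S)-4-bromo-2-methylpent-4-enoyl]-1,3-oxazolidin-2-one, via sodium enolate 8 (not isolated)
Conditions: NaN(SiMe3)2, THF, −78 °C; then 7, −78 → −40 °C
Reagents that add atoms: none
Why: Evans asymmetric alkylation, in which the chelated (Z)-sodium enolate is attacked by the allylic bromide on the face opposite the benzyl group of the (R)-auxiliary, sets the (S) configuration of the future C8 while the vinylic bromide of 7 stays untouched.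

Step 6
Reactants: 9 (4R)-4-benzyl-3-[(2S)-4-bromo-2-methylpent-4-enoyl]-1,3-oxazolidin-2-one
Product: 10 (S)-4-bromo-2-methylpent-4-en-1-ol
Conditions: LiBH4, THF, 0 °C → rt
Reagents that add atoms: none
Why: Reductive cleavage of the N-acyl oxazolidinone with LiBH4 releases the primary alcohol and the auxiliary without affecting the α-stereocentre or the vinyl bromide.

Step 7
Reactants: 10 (S)-4-bromo-2-methylpent-4-en-1-ol
Product: 11 (S)-4-bromo-2-methylpent-4-enal
Conditions: Dess–Martin periodinane, CH2Cl2, 0 °C → rt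
Reagents that add atoms: none
Why: Dess–Martin oxidation gives the α-branched aldehyde under near-neutral conditions that should not epimerise C8.

Step 8
Reactants: 11 (S)-4-bromo-2-methylpent-4-enal
Product: 12 (S)-5-bromo-3-methylhex-5-en-1-yne
Conditions: dimethyl (1-diazo-2-oxopropyl)phosphonate, K2CO3, MeOH, 0 °C → rt
Reagents that add atoms: dimethyl (1-diazo-2-oxopropyl)phosphonate, COP(=O)(OC)C(=[N+]=[N-])C(C)=O
Why: Seyferth–Gilbert homologation in its Ohira–Bestmann form converts the aldehyde to the terminal alkyne with carbonate in methanol, which is mild enough to keep the α-stereocentre.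

Step 9
Reactants: 12 (S)-5-bromo-3-methylhex-5-en-1-yne; 5 methyl (R)-2-(TBSO-methyl)oxirane-2-carboxylate
Product: 14 methyl (2R,6S)-8-bromo-2-hydroxy-6-methyl-2-(TBSO-methyl)non-8-en-4-ynoate, via lithium acetylide 13 (not isolated)
Conditions: 12 (1.3 equiv), n-BuLi, THF, −78 °C; BF3·OEt2; then 5, −78 °C; aqueous work-up
Reagents that add atoms: none
Why: BF3-promoted opening of the epoxide by the lithium acetylide is an SN2 attack at the unsubstituted epoxide carbon (future C5), so the fully substituted C4 keeps its configuration and becomes the tertiary carbinol, while the ester (which also suppresses cation character at C4) is not attacked at −78 °C.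

Step 10
Reactants: 14 methyl (2R,6S)-8-bromo-2-hydroxy-6-methyl-2-(TBSO-methyl)non-8-en-4-ynoate
Product: 16 methyl (3E,5R)-3-[(2S)-4-bromo-2-methylpent-4-en-1-ylidene]-2,2-dimethyl-5-(TBSO-methyl)-1,2-oxasilolane-5-carboxylate, via dimethylsilyl ether 15 (not isolated)
Conditions: (HMe2Si)2NH, 60 °C, then evaporation; Pt2[(CH2=CHSiMe2)2O]3 (zerovalent platinum, 1 mol%), THF, rt
Reagents that add atoms: 1,1,3,3-tetramethyldisilazane, C[SiH](C)N[SiH](C)C
Why: Silylation of the tertiary alcohol followed by platinum-catalysed intramolecular hydrosilylation proceeds by syn 5-exo-dig addition of Si–H, which places silicon on C6 and hydrogen on C7 and thereby fixes the cis relationship of C5 and C8 needed in the enol ether.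

Step 11
Reactants: 16 methyl (3E,5R)-3-[(2S)-4-bromo-2-methylpent-4-en-1-ylidene]-2,2-dimethyl-5-(TBSO-methyl)-1,2-oxasilolane-5-carboxylate
Product: 18 methyl (2R,4E,6S)-8-bromo-2-hydroxy-4-iodo-6-methyl-2-(TBSO-methyl)nona-4,8-dienoate, via fluoroalkoxysilyl ether 17 (not isolated)
Conditions: NIS, (CF3)2CHOH, 0 °C; then K2CO3 (cat.), MeOH, 0 °C
Reagents that add atoms: N-iodosuccinimide, O=C1CCC(=O)N1I
Why: Iododesilylation of the alkenylsilane (electrophilic ipso substitution) replaces silicon by iodine with retention of alkene geometry, the electron-poor 2-bromoalkene is left alone, and methanolysis then removes the silicon residue from the C4 oxygen.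

Step 12
Reactants: 18 methyl (2R,4E,6S)-8-bromo-2-hydroxy-4-iodo-6-methyl-2-(TBSO-methyl)nona-4,8-dienoate
Product: 19 methyl (2R,4E,6S)-8-bromo-4-iodo-6-methyl-2-(TBSO-methyl)-2-(TESO)nona-4,8-dienoate
Conditions: Et3SiOTf, 2,6-lutidine, CH2Cl2, −78 → 0 °C
Reagents that add atoms: triethylsilyl trifluoromethanesulfonate, CC[Si](CC)(CC)OS(=O)(=O)C(F)(F)F
Why: Silylation of the hindered tertiary alcohol with the silyl triflate and 2,6-lutidine gives the TES ether that masks the C4 hydroxyl until the last step.

Step 13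
Reactants: 19 methyl (2R,4E,6S)-8-bromo-4-iodo-6-methyl-2-(TBSO-methyl)-2-(TESO)nona-4,8-dienoate
Product: 20 methyl (2R,4E,6S)-8-bromo-4-methoxy-6-methyl-2-(TBSO-methyl)-2-(TESO)nona-4,8-dienoate
Conditions: CuI (10 mol%), 3,4,7,8-tetramethyl-1,10-phenanthroline (20 mol%), Cs2CO3, MeOH, toluene, 80 °C
Reagents that add atoms: methanol, CO
Why: Copper-catalysed Ullmann-type C–O coupling of the alkenyl iodide with methanol proceeds with retention, so methoxy takes the place of iodine trans to C8 and the (E)-enol ether results, while the C10 bromide should react far more slowly and methanol cannot change a methyl ester.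

Step 14
Reactants: 21 rac-pent-1-yn-3-ol
Product: 23 rac-(Z)-1-iodo-2-methylpent-1-en-3-ol, via alkenylmagnesium chelate 22 (not isolated)
Conditions: MeMgBr (3 equiv), CuI (10 mol%), THF, −10 °C → rt; then I2, −78 → 0 °C
Reagents that add atoms: methylmagnesium bromide, C[Mg]Br; iodine, II
Why: Copper-catalysed anti-carbomagnesiation of the propargylic magnesium alkoxide adds methyl to the internal alkyne carbon and magnesium to the terminal one within a five-membered chelate, and iodinolysis with retention gives the (Z)-iodoalkene as the racemate.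

Step 15
Reactants: 23 rac-(Z)-1-iodo-2-methylpent-1-en-3-ol
Product: 24 (3S,1Z)-1-iodo-2-methylpent-1-en-3-ol
Conditions: immobilised Candida antarctica lipase B, vinyl acetate, hexane, 30 °C, stopped just past half conversion; chromatography
Reagents that add atoms: none
Why: Lipase-catalysed kinetic resolution by acyl transfer acetylates the (R)-alcohol, whose large alkenyl and medium ethyl groups match the enzyme pockets, and leaves the (S)-alcohol carrying the future C13 centre.

Step 16
Reactants: 24 (3S,1Z)-1-iodo-2-methylpent-1-en-3-ol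
Product: 25 (3S,1Z)-2-methyl-1-(pinB)pent-1-en-3-ol
Conditions: B2pin2, PdCl2(PPh3)2 (3 mol%), PPh3, KOPh, toluene, 50 °C
Reagents that add atoms: bis(pinacolato)diboron, CC1(C)OB(OC1(C)C)B1OC(C)(C)C(C)(C)O1
Why: Miyaura borylation of the alkenyl iodide with phenoxide as base proceeds with retention of the (Z) geometry and tolerates the free hydroxyl.

Step 17
Reactants: 20 methyl (2R,4E,6S)-8-bromo-4-methoxy-6-methyl-2-(TBSO-methyl)-2-(TESO)nona-4,8-dienoate; 25 (3S,1Z)-2-methyl-1-(pinB)pent-1-en-3-ol
Product: 26 methyl (2R,4E,6S,9Z,11S)-11-hydroxy-4-methoxy-6,10-dimethyl-8-methylidene-2-(TBSO-methyl)-2-(TESO)trideca-4,9-dienoate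
Conditions: PdCl2(dppf) (5 mol%), K3PO4, THF/H2O, 50 °C
Reagents that add atoms: none
Why: Suzuki–Miyaura coupling of the unhindered 2-bromoalkene with the (Z)-alkenyl boronate joins C10 to C11 with retention at both alkenes and gives the 2-substituted 1,3-diene under basic conditions that spare the enol ether, the ester and the silyl ethers.

Step 18
Reactants: 26 methyl (2R,4E,6S,9Z,11S)-11-hydroxy-4-methoxy-6,10-dimethyl-8-methylidene-2-(TBSO-methyl)-2-(TESO)trideca-4,9-dienoate
Product: 27 (2R,4E,6S,9Z,11S)-11-hydroxy-4-methoxy-6,10-dimethyl-8-methylidene-2-(TBSO-methyl)-2-(TESO)trideca-4,9-dienal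
Conditions: iBu2AlH (2.5 equiv), CH2Cl2, −78 °C; MeOH, then aq. potassium sodium tartrate
Reagents that add atoms: none
Why: Half-reduction of the α-silyloxy methyl ester with iBu2AlH at −78 °C should stop at the aluminium hemiacetal, which is stabilised by the neighbouring oxygen and the quaternary centre and releases the aldehyde on work-up, while the secondary hydroxyl is only converted to its aluminium alkoxide.

Step 19
Reactants: 27 (2R,4E,6S,9Z,11S)-11-hydroxy-4-methoxy-6,10-dimethyl-8-methylidene-2-(TBSO-methyl)-2-(TESO)trideca-4,9-dienal; 28 2-bromopropanoyl bromide (racemic)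
Product: 29 (3S,4Z,8S,9E,12R)-10-methoxy-4,8-dimethyl-6-methylidene-13-oxo-12-(TBSO-methyl)-12-(TESO)trideca-4,9-dien-3-yl 2-bromopropanoate (both bromide epimers)
Conditions: 28, pyridine, CH2Cl2, −20 → 0 °C
Reagents that add atoms: none
Why: Acylation of the secondary allylic alcohol with the acid bromide and pyridine (nucleophilic acyl substitution) installs the α-bromo ester as a mixture of bromide epimers, which does not matter because both give the same enolate.

Step 20
Reactants: 29 (3S,4Z,8S,9E,12R)-10-methoxy-4,8-dimethyl-6-methylidene-13-oxo-12-(TBSO-methyl)-12-(TESO)trideca-4,9-dien-3-yl 2-bromopropanoate (both bromide epimers)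
Product: 31 (5R,7E,9S,12Z,14S)-14-ethyl-4-hydroxy-7-methoxy-3,9,13-trimethyl-11-methylidene-5-(TBSO-methyl)-5-(TESO)-1-oxacyclotetradeca-7,12-dien-2-one (mixture at C2 and C3), via samarium enolate 30 (not isolated)
Conditions: SmI2 (divalent samarium, 4 equiv), THF, syringe-pump addition of 29 at −78 °C to a final 2 mM, then 0 °C; aqueous work-up
Reagents that add atoms: none
Why: Two single-electron transfers from divalent samarium cleave the C–Br bond of either bromide epimer and give one trivalent samarium ester enolate, which adds to the C3 aldehyde through a chelated six-membered transition state; the closest known reaction type is the SmI2-mediated intramolecular Reformatsky reaction that forms medium and large lactones. The 14-membered ring closes by 14-exo-trig attack of C2 on the aldehyde carbon and the product is the β-hydroxy lactone. The new centres C2 and C3 arise without control, which is accepted because C3 is erased by the oxidation of step 21 and C2, lying between the C1 and C3 carbonyls, is settled by equilibration in step 22. The step needs reduction of the α-bromo ester ahead of the aldehyde, secured by the much faster electron transfer to the activated C–Br bond at low temperature, and ring closure ahead of oligomerisation, secured by slow addition at high dilution. The aldehyde sits on the fully substituted C4 and cannot enolise, so the enolate is not lost by proton transfer, and the silyl ethers, the enol ether and the diene are inert to SmI2.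

Step 21
Reactants: 31 (5R,7E,9S,12Z,14S)-14-ethyl-4-hydroxy-7-methoxy-3,9,13-trimethyl-11-methylidene-5-(TBSO-methyl)-5-(TESO)-1-oxacyclotetradeca-7,12-dien-2-one (mixture at C2 and C3)
Product: 32 (5R,7E,9S,12Z,14S)-14-ethyl-7-methoxy-3,9,13-trimethyl-11-methylidene-5-(TBSO-methyl)-5-(TESO)-1-oxacyclotetradeca-7,12-diene-2,4-dione (mixture at C2)
Conditions: Dess–Martin periodinane, pyridine, CH2Cl2, 0 °C → rt
Reagents that add atoms: none
Why: Dess–Martin oxidation buffered with pyridine converts the C3 carbinol to the ketone, which removes the C3 stereocentre, without acid that would hydrolyse the enol ether.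

Step 22
Reactants: 32 (5R,7E,9S,12Z,14S)-14-ethyl-7-methoxy-3,9,13-trimethyl-11-methylidene-5-(TBSO-methyl)-5-(TESO)-1-oxacyclotetradeca-7,12-diene-2,4-dione (mixture at C2)
Product: 34 (3R,5R,7E,9S,12Z,14S)-14-ethyl-5-hydroxy-5-(hydroxymethyl)-7-methoxy-3,9,13-trimethyl-11-methylidene-1-oxacyclotetradeca-7,12-diene-2,4-dione (the target), via desilylated C2-epimer mixture 33 (not isolated)
Conditions: Bu4NF, AcOH (1:1), THF, 0 °C → rt; then Et3N (cat.), CH2Cl2, rt
Reagents that add atoms: none
Why: Acetic acid-buffered fluoride cleaves the tertiary TES and the primary TBS ether (desilylation) without hydrolysing the enol ether, and the β-keto lactone, whose C2–H lies between two carbonyls, is then equilibrated through its enol by a trace of amine to the ring-preferred (2R) epimer.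

**Compound list**

1 | 2-methylidenepropane-1,3-diol | C=C(CO)CO | starting material
2 | 2-({[tert-butyl(dimethyl)silyl]oxy}methyl)prop-2-en-1-ol | C=C(CO)CO[Si](C)(C)C(C)(C)C | intermediate
3 | (R)-[2-({[tert-butyl(dimethyl)silyl]oxy}methyl)oxiran-2-yl]methanol | OC[C@]1(CO[Si](C)(C)C(C)(C)C)CO1 | intermediate
4 | (R)-2-({[tert-butyl(dimethyl)silyl]oxy}methyl)oxirane-2-carboxylic acid | OC(=O)[C@]1(CO[Si](C)(C)C(C)(C)C)CO1 | intermediate
5 | methyl (R)-2-({[tert-butyl(dimethyl)silyl]oxy}methyl)oxirane-2-carboxylate | COC(=O)[C@]1(CO[Si](C)(C)C(C)(C)C)CO1 | intermediate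
6 | (R)-4-benzyl-3-propanoyl-1,3-oxazolidin-2-one | CCC(=O)N1[C@H](Cc2ccccc2)COC1=O | starting material
7 | 2,3-dibromoprop-1-ene | C=C(Br)CBr | starting material
8 | sodium (Z)-1-[(4R)-4-benzyl-2-oxo-1,3-oxazolidin-3-yl]prop-1-en-1-olate (sodium enolate of 6) | C/C=C(\[O-])N1[C@H](Cc2ccccc2)COC1=O.[Na+] | intermediate
9 | (4R)-4-benzyl-3-[(2S)-4-bromo-2-methylpent-4-enoyl]-1,3-oxazolidin-2-one | C=C(Br)C[C@H](C)C(=O)N1[C@H](Cc2ccccc2)COC1=O | intermediate
10 | (S)-4-bromo-2-methylpent-4-en-1-ol | C=C(Br)C[C@H](C)CO | intermediate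
11 | (S)-4-bromo-2-methylpent-4-enal | C=C(Br)C[C@H](C)C=O | intermediate
12 | (S)-5-bromo-3-methylhex-5-en-1-yne | C=C(Br)C[C@H](C)C#C | intermediate
13 | [(3S)-5-bromo-3-methylhex-5-en-1-yn-1-yl]lithium (lithium acetylide of 12) | C=C(Br)C[C@H](C)C#C[Li] | intermediate
14 | methyl (2R,6S)-8-bromo-2-({[tert-butyl(dimethyl)silyl]oxy}methyl)-2-hydroxy-6-methylnon-8-en-4-ynoate | COC(=O)[C@](O)(CO[Si](C)(C)C(C)(C)C)CC#C[C@@H](C)CC(Br)=C | intermediate
15 | methyl (2R,6S)-8-bromo-2-({[tert-butyl(dimethyl)silyl]oxy}methyl)-2-[(dimethylsilyl)oxy]-6-methylnon-8-en-4-ynoate | COC(=O)[C@](O[SiH](C)C)(CO[Si](C)(C)C(C)(C)C)CC#C[C@@H](C)CC(Br)=C | intermediate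
16 | methyl (3E,5R)-3-[(2S)-4-bromo-2-methylpent-4-en-1-ylidene]-5-({[tert-butyl(dimethyl)silyl]oxy}methyl)-2,2-dimethyl-1,2-oxasilolane-5-carboxylate | COC(=O)[C@]1(CO[Si](C)(C)C(C)(C)C)C/C(=C\[C@@H](C)CC(Br)=C)[Si](C)(C)O1 | intermediate
17 | methyl (2R,4E,6S)-8-bromo-2-({[tert-butyl(dimethyl)silyl]oxy}methyl)-2-({[(1,1,1,3,3,3-hexafluoropropan-2-yl)oxy]dimethylsilyl}oxy)-4-iodo-6-methylnona-4,8-dienoate | COC(=O)[C@](O[Si](C)(C)OC(C(F)(F)F)C(F)(F)F)(CO[Si](C)(C)C(C)(C)C)C/C(I)=C\[C@@H](C)CC(Br)=C | intermediate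
18 | methyl (2R,4E,6S)-8-bromo-2-({[tert-butyl(dimethyl)silyl]oxy}methyl)-2-hydroxy-4-iodo-6-methylnona-4,8-dienoate | COC(=O)[C@](O)(CO[Si](C)(C)C(C)(C)C)C/C(I)=C\[C@@H](C)CC(Br)=C | intermediate
19 | methyl (2R,4E,6S)-8-bromo-2-({[tert-butyl(dimethyl)silyl]oxy}methyl)-4-iodo-6-methyl-2-[(triethylsilyl)oxy]nona-4,8-dienoate | COC(=O)[C@](O[Si](CC)(CC)CC)(CO[Si](C)(C)C(C)(C)C)C/C(I)=C\[C@@H](C)CC(Br)=C | intermediate
20 | methyl (2R,4E,6S)-8-bromo-2-({[tert-butyl(dimethyl)silyl]oxy}methyl)-4-methoxy-6-methyl-2-[(triethylsilyl)oxy]nona-4,8-dienoate | COC(=O)[C@](O[Si](CC)(CC)CC)(CO[Si](C)(C)C(C)(C)C)C/C(OC)=C\[C@@H](C)CC(Br)=C | intermediate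
21 | rac-pent-1-yn-3-ol | CCC(O)C#C | starting material
22 | 5-ethyl-4-methyl-2,5-dihydro-1,2-oxamagnesole (racemic alkenylmagnesium chelate) | CCC1O[Mg]C=C1C | intermediate
23 | rac-(Z)-1-iodo-2-methylpent-1-en-3-ol | CCC(O)/C(C)=C\I | intermediate
24 | (3S,1Z)-1-iodo-2-methylpent-1-en-3-ol | CC[C@H](O)/C(C)=C\I | intermediate
25 | (3S,1Z)-2-methyl-1-(4,4,5,5-tetramethyl-1,3,2-dioxaborolan-2-yl)pent-1-en-3-ol | CC[C@H](O)/C(C)=C\B1OC(C)(C)C(C)(C)O1 | intermediate
26 | methyl (2R,4E,6S,9Z,11S)-2-({[tert-butyl(dimethyl)silyl]oxy}methyl)-11-hydroxy-4-methoxy-6,10-dimethyl-8-methylidene-2-[(triethylsilyl)oxy]trideca-4,9-dienoate | COC(=O)[C@](O[Si](CC)(CC)CC)(CO[Si](C)(C)C(C)(C)C)C/C(OC)=C\[C@@H](C)CC(=C)/C=C(/C)[C@H](CC)O | intermediate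
27 | (2R,4E,6S,9Z,11S)-2-({[tert-butyl(dimethyl)silyl]oxy}methyl)-11-hydroxy-4-methoxy-6,10-dimethyl-8-methylidene-2-[(triethylsilyl)oxy]trideca-4,9-dienal | O=C[C@](O[Si](CC)(CC)CC)(CO[Si](C)(C)C(C)(C)C)C/C(OC)=C\[C@@H](C)CC(=C)/C=C(/C)[C@H](CC)O | intermediate
28 | 2-bromopropanoyl bromide (racemic) | CC(Br)C(Br)=O | starting material
29 | (3S,4Z,8S,9E,12R)-12-({[tert-butyl(dimethyl)silyl]oxy}methyl)-10-methoxy-4,8-dimethyl-6-methylidene-13-oxo-12-[(triethylsilyl)oxy]trideca-4,9-dien-3-yl 2-bromopropanoate (both bromide epimers) | O=C[C@](O[Si](CC)(CC)CC)(CO[Si](C)(C)C(C)(C)C)C/C(OC)=C\[C@@H](C)CC(=C)/C=C(/C)[C@H](CC)OC(=O)C(C)Br | intermediate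
30 | diiodosamarium ester enolate of 29 (trivalent samarium) | O=C[C@](O[Si](CC)(CC)CC)(CO[Si](C)(C)C(C)(C)C)C/C(OC)=C\[C@@H](C)CC(=C)/C=C(/C)[C@H](CC)OC(O[Sm](I)I)=CC | intermediate
31 | (5R,7E,9S,12Z,14S)-5-({[tert-butyl(dimethyl)silyl]oxy}methyl)-14-ethyl-4-hydroxy-7-methoxy-3,9,13-trimethyl-11-methylidene-5-[(triethylsilyl)oxy]-1-oxacyclotetradeca-7,12-dien-2-one, mixture at ring positions 3 and 4 (C2 and C3) | C=C1/C=C(/C)[C@H](CC)OC(=O)C(C)C(O)[C@](O[Si](CC)(CC)CC)(CO[Si](C)(C)C(C)(C)C)C/C(OC)=C\[C@@H](C)C1 | intermediate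
32 | (5R,7E,9S,12Z,14S)-5-({[tert-butyl(dimethyl)silyl]oxy}methyl)-14-ethyl-7-methoxy-3,9,13-trimethyl-11-methylidene-5-[(triethylsilyl)oxy]-1-oxacyclotetradeca-7,12-diene-2,4-dione, mixture at ring position 3 (C2) | C=C1/C=C(/C)[C@H](CC)OC(=O)C(C)C(=O)[C@](O[Si](CC)(CC)CC)(CO[Si](C)(C)C(C)(C)C)C/C(OC)=C\[C@@H](C)C1 | intermediate
33 | (5R,7E,9S,12Z,14S)-14-ethyl-5-hydroxy-5-(hydroxymethyl)-7-methoxy-3,9,13-trimethyl-11-methylidene-1-oxacyclotetradeca-7,12-diene-2,4-dione, mixture at ring position 3 (C2) | C=C1/C=C(/C)[C@H](CC)OC(=O)C(C)C(=O)[C@](O)(CO)C/C(OC)=C\[C@@H](C)C1 | intermediate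
34 | (3R,5R,7E,9S,12Z,14S)-14-ethyl-5-hydroxy-5-(hydroxymethyl)-7-methoxy-3,9,13-trimethyl-11-methylidene-1-oxacyclotetradeca-7,12-diene-2,4-dione | C=C1/C=C(/C)[C@H](CC)OC(=O)[C@H](C)C(=O)[C@](O)(CO)C/C(OC)=C\[C@@H](C)C1 | target

**Step count and risks**

Total steps: 22. Longest linear sequence: 15 steps (steps 5–13, then 17–22; the branch through steps 1–4 is equally long).

Steps most likely to fail:

1. Step 13 (copper-catalysed methoxylation). The catalyst may turn over poorly on the hindered, fully substituted alkenyl iodide. Conversion could then stall, while prolonged heating with carbonate in methanol begins to substitute the C10 bromide or to cleave silyl ethers. The fallback sets out from 19 and returns at 20. Miyaura borylation of the iodide (B2pin2, PdCl2(PPh3)2, KOPh, toluene, 50 °C; the iodide adds to palladium well before the bromide) gives, with retention, methyl (2R,4Z,6S)-8-bromo-2-({[tert-butyl(dimethyl)silyl]oxy}methyl)-6-methyl-4-(4,4,5,5-tetramethyl-1,3,2-dioxaborolan-2-yl)-2-[(triethylsilyl)oxy]nona-4,8-dienoate F1. Chan–Lam oxidative etherification with methanol (Cu(OAc)2, divalent copper, Et3N, MeOH, air, rt) then replaces boron by methoxy with retention and gives 20.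

2. Step 20 (samarium Reformatsky ring closure). Intermolecular addition to oligomers, plain reduction of the C–Br bond followed by protonation, or ketyl formation at the aldehyde with pinacol coupling may outrun the cyclisation. The fallback sets out from 27 and returns at 31; it forms C2–C3 first and closes the ring at the ester oxygen. Aldol addition of the lithium enolate of allyl propanoate (LiN(iPr)2, THF, −78 °C, in excess to allow for the free C13 hydroxyl) to 27 gives prop-2-en-1-yl (4R,6E,8S,11Z,13S)-4-({[tert-butyl(dimethyl)silyl]oxy}methyl)-3,13-dihydroxy-6-methoxy-2,8,12-trimethyl-10-methylidene-4-[(triethylsilyl)oxy]pentadeca-6,11-dienoate F2. Deallylation with Pd(PPh3)4 (zerovalent palladium) and morpholine gives (4R,6E,8S,11Z,13S)-4-({[tert-butyl(dimethyl)silyl]oxy}methyl)-3,13-dihydroxy-6-methoxy-2,8,12-trimethyl-10-methylidene-4-[(triethylsilyl)oxy]pentadeca-6,11-dienoic acid F3. Yamaguchi macrolactonisation onto the C13 hydroxyl (2,4,6-trichlorobenzoyl chloride, Et3N, then DMAP, toluene, high dilution) gives 31.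

3. Step 22 (desilylation and C2 equilibration). While fluoride removes the silyl groups, the freed C4 and primary hydroxyls may attack the β-keto lactone (ring contraction by translactonisation, retro-Claisen opening), and the C2 epimers may not converge fully. The fallback sets out from 31 and returns at 34; it desilylates before the oxidation, when no β-dicarbonyl unit is present. Bu4NF/AcOH on 31 gives (5R,7E,9S,12Z,14S)-14-ethyl-4,5-dihydroxy-5-(hydroxymethyl)-7-methoxy-3,9,13-trimethyl-11-methylidene-1-oxacyclotetradeca-7,12-dien-2-one F4. The secondary C3 carbinol of its vicinal C3/C4 diol is then oxidised chemoselectively with [(2,9-dimethyl-1,10-phenanthroline)Pd(OAc)]2(OTf)2 (divalent palladium) and benzoquinone in MeCN/H2O, a catalyst that prefers secondary over primary hydroxyls in polyols. Brief equilibration of C2 with a trace of Et3N then gives 34.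

**Further compounds**

F1 | step 13 | methyl (2R,4Z,6S)-8-bromo-2-({[tert-butyl(dimethyl)silyl]oxy}methyl)-6-methyl-4-(4,4,5,5-tetramethyl-1,3,2-dioxaborolan-2-yl)-2-[(triethylsilyl)oxy]nona-4,8-dienoate | COC(=O)[C@](O[Si](CC)(CC)CC)(CO[Si](C)(C)C(C)(C)C)C/C(B1OC(C)(C)C(C)(C)O1)=C\[C@@H](C)CC(Br)=C
F2 | step 20 | prop-2-en-1-yl (4R,6E,8S,11Z,13S)-4-({[tert-butyl(dimethyl)silyl]oxy}methyl)-3,13-dihydroxy-6-methoxy-2,8,12-trimethyl-10-methylidene-4-[(triethylsilyl)oxy]pentadeca-6,11-dienoate (mixture at C2 and C3) | C=CCOC(=O)C(C)C(O)[C@](O[Si](CC)(CC)CC)(CO[Si](C)(C)C(C)(C)C)C/C(OC)=C\[C@@H](C)CC(=C)/C=C(/C)[C@H](CC)O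
F3 | step 20 | (4R,6E,8S,11Z,13S)-4-({[tert-butyl(dimethyl)silyl]oxy}methyl)-3,13-dihydroxy-6-methoxy-2,8,12-trimethyl-10-methylidene-4-[(triethylsilyl)oxy]pentadeca-6,11-dienoic acid (mixture at C2 and C3) | OC(=O)C(C)C(O)[C@](O[Si](CC)(CC)CC)(CO[Si](C)(C)C(C)(C)C)C/C(OC)=C\[C@@H](C)CC(=C)/C=C(/C)[C@H](CC)O
F4 | step 22 | (5R,7E,9S,12Z,14S)-14-ethyl-4,5-dihydroxy-5-(hydroxymethyl)-7-methoxy-3,9,13-trimethyl-11-methylidene-1-oxacyclotetradeca-7,12-dien-2-one (mixture at ring positions 3 and 4) | C=C1/C=C(/C)[C@H](CC)OC(=O)C(C)C(O)[C@](O)(CO)C/C(OC)=C\[C@@H](C)C1
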